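**Plan**

- Retrosynthesis: ring C is opened at O1–C2 and C2–C3 (C2 comes from a formamide acetal) to an open 2-hydroxyphenyl benzyl ketone. The three aryl–CH2 bonds at C6, C8 and C3' are then cut back to aryl 1,1-dimethylallyl ethers on the oxygens at C5, C8a and C2'. Last, the C4–C4a bond is cut to a ring A aryllithium and a ring B arylacetamide.
- Enabling feature: C6, C8 and C3' each stand next to an oxygen-bearing carbon (C5, C8a, C2') whose other neighbour (C4a, C4a, C1') carries no hydrogen. An allyl group leaving any of these oxygens by a [3,3] shift therefore has only one carbon on which it can come to rest.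
- Forward order: ring B enters as a lactone, which keeps its ortho oxygen distinct from the para oxygen, and ring A as a tribenzyl ether. They are joined as the ketone without acid, because an ortho-hydroxybenzyl aryl ketone cyclodehydrates to a 2-arylbenzofuran under acid. The ring A oxygens are then freed and the para one is capped. The tertiary propargyl ethers are made in two stages (the two readily alkylated hydroxyls first, the chelated one second) and semihydrogenated, and the threefold Claisen rearrangement places all three prenyl groups.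
- Ring C is the only ring formed. It is closed in the penultimate step, after the ring B ortho hydroxyl has been capped, and a single acid step then frees the four phenols.
- Stereochemistry: the target has no stereocentre and every prenyl alkene ends in two identical methyl groups, so nothing has to be set or preserved.

Key step: step 10

Assumption: the three carbon-skeleton starting materials (1, 4 and 12) are taken as purchasable; the push–pull enaminone formed in step 12 interconverts between its two double-bond geometries, so no geometry is assigned to it.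

**Route**

Step 1
Reactants: 1 6-hydroxybenzofuran-2(3H)-one
Product: 2 6-(methoxymethoxy)benzofuran-2(3H)-one
Conditions: MOMCl (1.2 equiv), i-Pr2NEt (1.5 equiv), CH2Cl2, 0 °C
Reagents that add atoms: chloromethyl methyl ether, COCCl
Why: Williamson-type acetal ether formation on the only free hydroxyl, the ortho oxygen being held in the lactone, with an amine too weak to ionise the lactone C3–H appreciably in CH2Cl2, so that the two oxygens of ring B leave this step differentiated.

Step 2
Reactants: 2 6-(methoxymethoxy)benzofuran-2(3H)-one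
Product: 3 2-[2-hydroxy-4-(methoxymethoxy)phenyl]-1-(morpholin-4-yl)ethan-1-one
Conditions: morpholine (1.5 equiv), THF, 20 °C
Reagents that add atoms: morpholine, C1COCCN1
Why: Aminolysis of a phenolic lactone by a secondary amine, which should open the ring at ambient temperature to a morpholine amide (a Weinreb-amide surrogate) and uncover the ortho hydroxyl alone.

Step 3
Reactants: 4 1,3,5-tris(benzyloxy)benzene
Product: 5 2-bromo-1,3,5-tris(benzyloxy)benzene
Conditions: NBS (1.0 equiv), MeCN–CH2Cl2, −20 → 0 °C
Reagents that add atoms: N-bromosuccinimide, O=C1CCC(=O)N1Br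
Why: Electrophilic aromatic bromination of a threefold symmetric, strongly activated arene in which all ring positions are equivalent, so one equivalent of NBS at low temperature should stop at the single monobromide.

Step 4
Reactants: 5 2-bromo-1,3,5-tris(benzyloxy)benzene; 3 2-[2-hydroxy-4-(methoxymethoxy)phenyl]-1-(morpholin-4-yl)ethan-1-one
Product: 9 1-[2,4,6-tris(benzyloxy)phenyl]-2-[2-hydroxy-4-(methoxymethoxy)phenyl]ethan-1-one, via lithium phenoxide 6 (not isolated), via 2,4,6-tris(benzyloxy)phenyllithium 7 (not isolated), via dilithium aminal alkoxide 8 (not isolated)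
Conditions: 5 (1.3 equiv), n-BuLi (1.25 equiv), THF, −78 °C; 3 + LiN(SiMe3)2 (1.05 equiv), THF, −78 °C, added by cannula; −78 → −20 °C; then H2O
Reagents that add atoms: none
Why: Bromine–lithium exchange followed by acylation of the aryllithium with a morpholine amide, whose tetrahedral lithium aminal alkoxide persists until the quench and so cannot add twice, while prior conversion of the phenol into its lithium salt removes the acidic proton and lowers the acidity of the neighbouring methylene, and the absence of acid keeps the ortho-hydroxybenzyl ketone from cyclodehydrating to a benzofuran.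

Step 5
Reactants: 9 1-[2,4,6-tris(benzyloxy)phenyl]-2-[2-hydroxy-4-(methoxymethoxy)phenyl]ethan-1-one
Product: 10 2-[2-hydroxy-4-(methoxymethoxy)phenyl]-1-(2,4,6-trihydroxyphenyl)ethan-1-one
Conditions: H2 (1 atm), Pd/C, EtOAc–MeOH, 20 °C
Reagents that add atoms: none
Why: Catalytic hydrogenolysis of aryl benzyl ethers under neutral conditions, which should leave the acetal and the aryl ketone (deactivated by two ortho oxygens) untouched and expose the acid-sensitive ortho-hydroxybenzyl ketone motif to no acid.

Step 6
Reactants: 10 2-[2-hydroxy-4-(methoxymethoxy)phenyl]-1-(2,4,6-trihydroxyphenyl)ethan-1-one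
Product: 11 1-[2,6-dihydroxy-4-(methoxymethoxy)phenyl]-2-[2-hydroxy-4-(methoxymethoxy)phenyl]ethan-1-one
Conditions: MOMCl (1.05 equiv), i-Pr2NEt (1.1 equiv), THF, −20 → 0 °C
Reagents that add atoms: chloromethyl methyl ether, COCCl
Why: Selective Williamson-type O-alkylation of the most acidic hydroxyl, the one para to the carbonyl (a vinylogous carboxylic acid), because the two ortho hydroxyls are hydrogen-bonded to the ketone and the ring B hydroxyl is a less acidic, ortho-substituted phenol that one equivalent of weak base should not ionise.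

Step 7
Reactants: 11 1-[2,6-dihydroxy-4-(methoxymethoxy)phenyl]-2-[2-hydroxy-4-(methoxymethoxy)phenyl]ethan-1-one; 12 3-chloro-3-methylbut-1-yne
Product: 13 1-[2-hydroxy-4-(methoxymethoxy)-6-(2-methylbut-3-yn-2-yloxy)phenyl]-2-[4-(methoxymethoxy)-2-(2-methylbut-3-yn-2-yloxy)phenyl]ethan-1-one
Conditions: 12 (2.3 equiv), DBU (2.6 equiv), CuCl2·2H2O (2 mol%), MeCN, −5 → 0 °C
Reagents that add atoms: 3-chloro-3-methylbut-1-yne (the second equivalent of 12), C#CC(C)(C)Cl
Why: Copper-catalysed propargylic etherification, in which the copper acetylide of the tertiary chloride ionises to a propargyl/allenylidene cation equivalent that a DBU-generated phenoxide captures at the tertiary carbon; at 0 °C with a small excess of chloride the ring B hydroxyl and one of the two equivalent ring A hydroxyls should react, while the last ring A hydroxyl, hydrogen-bonded to the ketone and now next to a bulky ether, lags behind as in the familiar partial alkylation of 2,6-dihydroxyaryl ketones.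

Step 8
Reactants: 13 1-[2-hydroxy-4-(methoxymethoxy)-6-(2-methylbut-3-yn-2-yloxy)phenyl]-2-[4-(methoxymethoxy)-2-(2-methylbut-3-yn-2-yloxy)phenyl]ethan-1-one; 12 3-chloro-3-methylbut-1-yne
Product: 14 1-[2,6-bis(2-methylbut-3-yn-2-yloxy)-4-(methoxymethoxy)phenyl]-2-[2-(2-methylbut-3-yn-2-yloxy)-4-(methoxymethoxy)phenyl]ethan-1-one
Conditions: 12 (3 equiv), DBU (3.5 equiv), CuCl2·2H2O (5 mol%), MeCN, 0 → 25 °C
Reagents that add atoms: none
Why: The same copper-catalysed propargylic etherification, now driven with a larger excess of the chloride, more catalyst and a higher temperature to engage the remaining hydroxyl, whose hydrogen bond is weakened because the tertiary ether on the other ortho oxygen pushes the carbonyl out of the ring plane.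

Step 9
Reactants: 14 1-[2,6-bis(2-methylbut-3-yn-2-yloxy)-4-(methoxymethoxy)phenyl]-2-[2-(2-methylbut-3-yn-2-yloxy)-4-(methoxymethoxy)phenyl]ethan-1-one
Product: 15 1-[2,6-bis(2-methylbut-3-en-2-yloxy)-4-(methoxymethoxy)phenyl]-2-[2-(2-methylbut-3-en-2-yloxy)-4-(methoxymethoxy)phenyl]ethan-1-one
Conditions: H2 (1 atm, stopped after 3 equiv), Pd/CaCO3–Pb(OAc)2 (Lindlar catalyst), quinoline, EtOAc, 20 °C
Reagents that add atoms: none
Why: Lindlar semihydrogenation of terminal alkynes, which with quinoline as a further poison should stop at the vinyl stage and leave the aryl ketone, the acetals and the aryl ethers alone.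

Step 10
Reactants: 15 1-[2,6-bis(2-methylbut-3-en-2-yloxy)-4-(methoxymethoxy)phenyl]-2-[2-(2-methylbut-3-en-2-yloxy)-4-(methoxymethoxy)phenyl]ethan-1-one
Product: 16 1-[2,6-dihydroxy-4-(methoxymethoxy)-3,5-bis(3-methylbut-2-en-1-yl)phenyl]-2-[2-hydroxy-4-(methoxymethoxy)-3-(3-methylbut-2-en-1-yl)phenyl]ethan-1-one
Conditions: PhNEt2 (degassed), 130 °C, Ar
Reagents that add atoms: none
Why: Each of the three aryl 1,1-dimethylallyl ethers should undergo a concerted suprafacial [3,3] shift through a chair-like six-membered transition state in which the terminal CH2 of the allyl unit bonds to the hydrogen-bearing ortho carbon, and the resulting 6-substituted cyclohexa-2,4-dienone enolises to the phenol, so the allylic transposition turns every branched ether into a linear 3-methylbut-2-enyl group on carbon. The closest known reaction is the aromatic Claisen rearrangement of tertiary allyl aryl ethers to ortho-prenylphenols, which runs well below the temperature needed for primary allyl ethers. No ring is closed and no stereocentre is created. The step needs site selectivity at three oxygens, and the substrate supplies it: each migrating oxygen (O2 and O6 of ring A, O2' of ring B) has one ortho carbon that is quaternary (C1 carrying the ketone, C1' carrying the methylene), so a shift onto that carbon cannot rearomatise by enolisation and productive migration ends only at C3, C5 and C3', while an onward Cope shift to the para carbon is not expected to compete because it would build the more hindered reverse-prenyl group at a position that is being filled by the neighbouring ether. The two para oxygens are acetals and cannot migrate, and the moderate temperature in a basic aniline solvent is chosen to hold back the known follow-up reactions, namely chroman closure of an ortho-prenylphenol, loss of isoprene from a tertiary ether and cyclodehydration of the freed ring B hydroxyl onto the ketone.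

Step 11
Reactants: 16 1-[2,6-dihydroxy-4-(methoxymethoxy)-3,5-bis(3-methylbut-2-en-1-yl)phenyl]-2-[2-hydroxy-4-(methoxymethoxy)-3-(3-methylbut-2-en-1-yl)phenyl]ethan-1-one
Product: 17 1-[2-hydroxy-4,6-bis(methoxymethoxy)-3,5-bis(3-methylbut-2-en-1-yl)phenyl]-2-[2,4-bis(methoxymethoxy)-3-(3-methylbut-2-en-1-yl)phenyl]ethan-1-one
Conditions: MOMCl (4 equiv), i-Pr2NEt (6 equiv), CH2Cl2, 0 → 40 °C
Reagents that add atoms: chloromethyl methyl ether, COCCl
Why: Acetal ether formation with excess reagent, which should cap the ring B hydroxyl and one of the two equivalent ring A hydroxyls and then stop because the last hydroxyl is locked in a hydrogen bond to the ketone, the ring B oxygen being blocked so that it cannot close a furan onto the enaminone of the next step.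

Step 12
Reactants: 17 1-[2-hydroxy-4,6-bis(methoxymethoxy)-3,5-bis(3-methylbut-2-en-1-yl)phenyl]-2-[2,4-bis(methoxymethoxy)-3-(3-methylbut-2-en-1-yl)phenyl]ethan-1-one
Product: 19 5,7-bis(methoxymethoxy)-3-[2,4-bis(methoxymethoxy)-3-(3-methylbut-2-en-1-yl)phenyl]-6,8-bis(3-methylbut-2-en-1-yl)-4H-chromen-4-one, via enaminone 18 (not isolated)
Conditions: Me2NCH(OMe)2 (3 equiv), toluene, 95 °C
Reagents that add atoms: N,N-dimethylformamide dimethyl acetal, COC(OC)N(C)C
Why: Standard isoflavone synthesis from a 2-hydroxyphenyl benzyl ketone, in which the activated methylene condenses with the formamide acetal to the enaminone and the chelated phenol then adds to its β-carbon (6-endo-trig addition–elimination) with loss of dimethylamine to close ring C.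

Step 13
Reactants: 19 5,7-bis(methoxymethoxy)-3-[2,4-bis(methoxymethoxy)-3-(3-methylbut-2-en-1-yl)phenyl]-6,8-bis(3-methylbut-2-en-1-yl)-4H-chromen-4-one
Product: 20 euchrenone b2 (5,7-dihydroxy-3-[2,4-dihydroxy-3-(3-methylbut-2-en-1-yl)phenyl]-6,8-bis(3-methylbut-2-en-1-yl)-4H-chromen-4-one)
Conditions: HCl (1.25 M in MeOH), THF, 40 °C
Reagents that add atoms: none
Why: Acid-catalysed transacetalisation of aryl methoxymethyl ethers to methanol, a routine deprotection of prenylated flavonoids, run at low acid strength and moderate temperature so that the four acetals should be cleaved before the freed phenols add to the prenyl double bonds.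

**Compound list**

1 | 6-hydroxybenzofuran-2(3H)-one | O=C1Cc2ccc(O)cc2O1 | starting material
2 | 6-(methoxymethoxy)benzofuran-2(3H)-one | COCOc1ccc2CC(=O)Oc2c1 | intermediate
3 | 2-[2-hydroxy-4-(methoxymethoxy)phenyl]-1-(morpholin-4-yl)ethan-1-one | COCOc1ccc(CC(=O)N2CCOCC2)c(O)c1 | intermediate
4 | 1,3,5-tris(benzyloxy)benzene | c1ccc(COc2cc(OCc3ccccc3)cc(OCc3ccccc3)c2)cc1 | starting material
5 | 2-bromo-1,3,5-tris(benzyloxy)benzene | Brc1c(OCc2ccccc2)cc(OCc2ccccc2)cc1OCc1ccccc1 | intermediate
6 | lithium 5-(methoxymethoxy)-2-[2-(morpholin-4-yl)-2-oxoethyl]phenolate (not isolated) | [Li+].COCOc1ccc(CC(=O)N2CCOCC2)c([O-])c1 | intermediate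
7 | 2,4,6-tris(benzyloxy)phenyllithium (not isolated) | [Li]c1c(OCc2ccccc2)cc(OCc2ccccc2)cc1OCc1ccccc1 | intermediate
8 | dilithium aminal alkoxide, tetrahedral adduct of 7 to 6 (not isolated) | [Li+].[Li+].COCOc1ccc(CC([O-])(N2CCOCC2)c2c(OCc3ccccc3)cc(OCc3ccccc3)cc2OCc2ccccc2)c([O-])c1 | intermediate
9 | 1-[2,4,6-tris(benzyloxy)phenyl]-2-[2-hydroxy-4-(methoxymethoxy)phenyl]ethan-1-one | COCOc1ccc(CC(=O)c2c(OCc3ccccc3)cc(OCc3ccccc3)cc2OCc2ccccc2)c(O)c1 | intermediate
10 | 2-[2-hydroxy-4-(methoxymethoxy)phenyl]-1-(2,4,6-trihydroxyphenyl)ethan-1-one | COCOc1ccc(CC(=O)c2c(O)cc(O)cc2O)c(O)c1 | intermediate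
11 | 1-[2,6-dihydroxy-4-(methoxymethoxy)phenyl]-2-[2-hydroxy-4-(methoxymethoxy)phenyl]ethan-1-one | COCOc1ccc(CC(=O)c2c(O)cc(OCOC)cc2O)c(O)c1 | intermediate
12 | 3-chloro-3-methylbut-1-yne | C#CC(C)(C)Cl | starting material
13 | 1-[2-hydroxy-4-(methoxymethoxy)-6-(2-methylbut-3-yn-2-yloxy)phenyl]-2-[4-(methoxymethoxy)-2-(2-methylbut-3-yn-2-yloxy)phenyl]ethan-1-one | C#CC(C)(C)Oc1cc(OCOC)cc(O)c1C(=O)Cc1ccc(OCOC)cc1OC(C)(C)C#C | intermediate
14 | 1-[2,6-bis(2-methylbut-3-yn-2-yloxy)-4-(methoxymethoxy)phenyl]-2-[2-(2-methylbut-3-yn-2-yloxy)-4-(methoxymethoxy)phenyl]ethan-1-one | C#CC(C)(C)Oc1cc(OCOC)cc(OC(C)(C)C#C)c1C(=O)Cc1ccc(OCOC)cc1OC(C)(C)C#C | intermediate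
15 | 1-[2,6-bis(2-methylbut-3-en-2-yloxy)-4-(methoxymethoxy)phenyl]-2-[2-(2-methylbut-3-en-2-yloxy)-4-(methoxymethoxy)phenyl]ethan-1-one | C=CC(C)(C)Oc1cc(OCOC)cc(OC(C)(C)C=C)c1C(=O)Cc1ccc(OCOC)cc1OC(C)(C)C=C | intermediate
16 | 1-[2,6-dihydroxy-4-(methoxymethoxy)-3,5-bis(3-methylbut-2-en-1-yl)phenyl]-2-[2-hydroxy-4-(methoxymethoxy)-3-(3-methylbut-2-en-1-yl)phenyl]ethan-1-one | O=C(Cc1ccc(OCOC)c(CC=C(C)C)c1O)c1c(O)c(CC=C(C)C)c(OCOC)c(CC=C(C)C)c1O | intermediate
17 | 1-[2-hydroxy-4,6-bis(methoxymethoxy)-3,5-bis(3-methylbut-2-en-1-yl)phenyl]-2-[2,4-bis(methoxymethoxy)-3-(3-methylbut-2-en-1-yl)phenyl]ethan-1-one | O=C(Cc1ccc(OCOC)c(CC=C(C)C)c1OCOC)c1c(O)c(CC=C(C)C)c(OCOC)c(CC=C(C)C)c1OCOC | intermediate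
18 | 3-(dimethylamino)-1-[2-hydroxy-4,6-bis(methoxymethoxy)-3,5-bis(3-methylbut-2-en-1-yl)phenyl]-2-[2,4-bis(methoxymethoxy)-3-(3-methylbut-2-en-1-yl)phenyl]prop-2-en-1-one (not isolated, geometry not fixed) | CN(C)C=C(C(=O)c1c(O)c(CC=C(C)C)c(OCOC)c(CC=C(C)C)c1OCOC)c1ccc(OCOC)c(CC=C(C)C)c1OCOC | intermediate
19 | 5,7-bis(methoxymethoxy)-3-[2,4-bis(methoxymethoxy)-3-(3-methylbut-2-en-1-yl)phenyl]-6,8-bis(3-methylbut-2-en-1-yl)-4H-chromen-4-one | COCOc1ccc(-c2coc3c(CC=C(C)C)c(OCOC)c(CC=C(C)C)c(OCOC)c3c2=O)c(OCOC)c1CC=C(C)C | intermediate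
20 | euchrenone b2, 5,7-dihydroxy-3-[2,4-dihydroxy-3-(3-methylbut-2-en-1-yl)phenyl]-6,8-bis(3-methylbut-2-en-1-yl)-4H-chromen-4-one | CC(C)=CCc1c(O)ccc(-c2coc3c(CC=C(C)C)c(O)c(CC=C(C)C)c(O)c3c2=O)c1O | target

**Step count and risks**

Total steps: 13. Longest linear sequence: 12 steps (from 1 through steps 1, 2 and 4 to 13; the ring A branch from 4 is 11 steps).

Step 8. What may go wrong: etherification of the last ring A oxygen may stall, because that hydroxyl is hydrogen-bonded to the ketone and flanked by a tertiary ether. The doubly benzylic methylene may also be alkylated on carbon under the more forcing conditions. The fallback sets out from 11 and forms the three tertiary allyl ethers directly by a branched-selective Tsuji–Trost O-allylation with tert-butyl 2-methylbut-3-en-2-yl carbonate and Pd(PPh3)4 in THF at 0 °C. Here the phenoxide attacks the more substituted terminus of the π-allyl palladium cation under kinetic control, and that cation is a more reactive electrophile for the chelated oxygen. This gives 15 without the propargyl ethers and without the semihydrogenation, and the route resumes at 15. The detour makes no new compound (F0).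

Step 4. What may go wrong: the aryllithium may act as a base toward the amide methylene, or the phenoxide aggregate may stay unreactive, so that the protonated arene is returned and little ketone forms. The fallback sets out from 2. Reduction with i-Bu2AlH in CH2Cl2 at −78 °C should give the racemic lactol 6-(methoxymethoxy)-2,3-dihydrobenzofuran-2-ol F1. Two equivalents of the aryllithium 7 should open it through its hydroxy-aldehyde form to the racemic diol 1-[2,4,6-tris(benzyloxy)phenyl]-2-[2-hydroxy-4-(methoxymethoxy)phenyl]ethan-1-ol F2, the aldehyde being far more electrophilic than the amide. MnO2 in CH2Cl2 should then oxidise the benzylic carbinol to the ketone 9, where the route continues.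

Step 13. What may go wrong: under the acid needed to cleave four acetals, the liberated phenols or methanol may add across the adjacent prenyl double bonds and close 2,2-dimethylchroman rings. The fallback sets out from 14, where no prenyl group is yet on carbon and the tertiary propargylic ethers tolerate acid, and it returns at the target 20. Methanolic HCl should remove the two acetals to give 1-[4-hydroxy-2,6-bis(2-methylbut-3-yn-2-yloxy)phenyl]-2-[4-hydroxy-2-(2-methylbut-3-yn-2-yloxy)phenyl]ethan-1-one F3. Semihydrogenation as in step 9 should give 1-[4-hydroxy-2,6-bis(2-methylbut-3-en-2-yloxy)phenyl]-2-[4-hydroxy-2-(2-methylbut-3-en-2-yloxy)phenyl]ethan-1-one F4. The same threefold rearrangement as in step 10 should then give 1-[2,4,6-trihydroxy-3,5-bis(3-methylbut-2-en-1-yl)phenyl]-2-[2,4-dihydroxy-3-(3-methylbut-2-en-1-yl)phenyl]ethan-1-one F5. Allyl bromide and K2CO3 in acetone should cap every hydroxyl except the chelated one, giving 1-[2-hydroxy-4,6-bis(allyloxy)-3,5-bis(3-methylbut-2-en-1-yl)phenyl]-2-[2,4-bis(allyloxy)-3-(3-methylbut-2-en-1-yl)phenyl]ethan-1-one F6. The formamide acetal should convert this through the enaminone 3-(dimethylamino)-1-[2-hydroxy-4,6-bis(allyloxy)-3,5-bis(3-methylbut-2-en-1-yl)phenyl]-2-[2,4-bis(allyloxy)-3-(3-methylbut-2-en-1-yl)phenyl]prop-2-en-1-one F7 into 5,7-bis(allyloxy)-3-[2,4-bis(allyloxy)-3-(3-methylbut-2-en-1-yl)phenyl]-6,8-bis(3-methylbut-2-en-1-yl)-4H-chromen-4-one F8. Pd(PPh3)4 with morpholine in THF should then remove the four O-allyl groups under neutral conditions to give 20.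

Further compounds
F0 | step 8 | none | none
F1 | step 4 | 6-(methoxymethoxy)-2,3-dihydrobenzofuran-2-ol (racemic) | COCOc1ccc2CC(O)Oc2c1
F2 | step 4 | 1-[2,4,6-tris(benzyloxy)phenyl]-2-[2-hydroxy-4-(methoxymethoxy)phenyl]ethan-1-ol (racemic) | COCOc1ccc(CC(O)c2c(OCc3ccccc3)cc(OCc3ccccc3)cc2OCc2ccccc2)c(O)c1
F3 | step 13 | 1-[4-hydroxy-2,6-bis(2-methylbut-3-yn-2-yloxy)phenyl]-2-[4-hydroxy-2-(2-methylbut-3-yn-2-yloxy)phenyl]ethan-1-one | C#CC(C)(C)Oc1cc(O)cc(OC(C)(C)C#C)c1C(=O)Cc1ccc(O)cc1OC(C)(C)C#C
F4 | step 13 | 1-[4-hydroxy-2,6-bis(2-methylbut-3-en-2-yloxy)phenyl]-2-[4-hydroxy-2-(2-methylbut-3-en-2-yloxy)phenyl]ethan-1-one | C=CC(C)(C)Oc1cc(O)cc(OC(C)(C)C=C)c1C(=O)Cc1ccc(O)cc1OC(C)(C)C=C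
F5 | step 13 | 1-[2,4,6-trihydroxy-3,5-bis(3-methylbut-2-en-1-yl)phenyl]-2-[2,4-dihydroxy-3-(3-methylbut-2-en-1-yl)phenyl]ethan-1-one | O=C(Cc1ccc(O)c(CC=C(C)C)c1O)c1c(O)c(CC=C(C)C)c(O)c(CC=C(C)C)c1O
F6 | step 13 | 1-[2-hydroxy-4,6-bis(allyloxy)-3,5-bis(3-methylbut-2-en-1-yl)phenyl]-2-[2,4-bis(allyloxy)-3-(3-methylbut-2-en-1-yl)phenyl]ethan-1-one | O=C(Cc1ccc(OCC=C)c(CC=C(C)C)c1OCC=C)c1c(O)c(CC=C(C)C)c(OCC=C)c(CC=C(C)C)c1OCC=C
F7 | step 13 | 3-(dimethylamino)-1-[2-hydroxy-4,6-bis(allyloxy)-3,5-bis(3-methylbut-2-en-1-yl)phenyl]-2-[2,4-bis(allyloxy)-3-(3-methylbut-2-en-1-yl)phenyl]prop-2-en-1-one (not isolated, geometry not fixed) | CN(C)C=C(C(=O)c1c(O)c(CC=C(C)C)c(OCC=C)c(CC=C(C)C)c1OCC=C)c1ccc(OCC=C)c(CC=C(C)C)c1OCC=C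
F8 | step 13 | 5,7-bis(allyloxy)-3-[2,4-bis(allyloxy)-3-(3-methylbut-2-en-1-yl)phenyl]-6,8-bis(3-methylbut-2-en-1-yl)-4H-chromen-4-one | C=CCOc1ccc(-c2coc3c(CC=C(C)C)c(OCC=C)c(CC=C(C)C)c(OCC=C)c3c2=O)c(OCC=C)c1CC=C(C)C
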